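Remark: the C2–C8' biaryl axis is drawn without configuration, so it is treated as not configurationally defined and is not controlled. Compounds 1, 11 and 22 are taken as purchasable.

## Analysis of the target

The target joins C2 of a 5-hydroxy-7-methyl-1,4-naphthoquinone (ring A = cresol ring C4a/C5–C8/C8a, ring B = quinone ring C1–C4) to C8' of a 7'-methylchromone (ring C = benzo ring, ring D = pyranone). The chromone carries a carboxylic acid at C5', peri to the C4' carbonyl. There is no stereocentre; the only possible stereo-element is the hindered C2–C8' axis, flanked by C1=O, C3–H, the C7' methyl group and O1'. The quinone with its free C3–H is sensitive to bases, nucleophiles and light, and the pyranone is opened at C2' by hydroxide and amines. Strongly basic or nucleophilic steps are therefore excluded once either ring exists.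

Three things make the synthesis hard:
- The juglone regiochemistry: the hydroxyl at C5 must be peri to C4=O, the carbonyl remote from the aryl group, with the methyl at C7.
- The biaryl bond, which carries three ortho substituents.
- Ring C, which carries five different substituents.

The strategy rests on one structural feature. C5 (oxygenated) and C8 (CH) sit on the adjacent carbons C4a and C8a of ring B, exactly as the formyl and methyl groups sit in a 2-methylbenzaldehyde, and C6–C7(CH3) corresponds to the double bond of a crotonate. Ring A can therefore be grown on an aryl-substituted hydroquinone dimethyl ether whose substitution pattern fixes the juglone regiochemistry by constitution. A 5-oxo-5,6,7,8-tetrahydro-1,4-naphthoquinone is an isomer of the naphthalene-1,4,5-triol, so every sp3 centre made on the way is erased by tautomerisation.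

## Retrosynthetic reasoning

**31 to 29 (via 30).** No skeletal bond is cut. Target 31 is the two-electron oxidation product of triol 30, and 30 is a tautomer of trione 29. The forward reaction has to move three hydrogens from C6, C7 and C8 to the three oxygens; the gain is that the C5 hydroxyl appears free, with no late ether cleavage next to a quinone.

**29 to 28 to 27.** The quinone of 29 comes from the para-dimethoxyarene 28 by oxidative demethylation. The carboxylic acid is unmasked one stage earlier (27 to 28) under aqueous acid, because neither chromone nor quinone tolerates hydroxide and the quinone should not be heated in acid.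

**27 to 25 to 24.** The C6–CO2R bond is cut. The ester is only an activating group for ring formation; it is removed from β-keto ester 25 by acid cleavage and decarboxylation after the carbinol of 24 has been oxidised. A tert-butyl ester is chosen so that this happens without touching the methyl ester on ring C.

**24 to 21 and 22.** The bonds C5–C6 and C7–C8 are cut together. This is the only place where ring A can be opened so that both fragments are simple and the regiochemistry is constitutional: the formyl carbon of 21 becomes C5 next to C4, and its methyl carbon becomes C8 next to C1. The forward reaction must turn the 2-methylbenzaldehyde 21 into a diene and add it to 22 with C8 bonding to the methyl-bearing alkene carbon.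

**21 to 20 and 10.** The C2–C8' bond is cut between the two aromatic halves. Cutting here keeps the synthesis convergent and puts the hindered bond formation on two robust fragments. The iodide is placed on the more hindered, electron-poor chromone and the boron on the electron-rich benzaldehyde.

**10 back to 1.** The boron of 10 replaces the bromine of 9. The bromine is placed with certainty by the free phenol of 7, whose para position and other ortho position are occupied; the corresponding dimethyl ether would offer two ring positions of similar reactivity. The C–CH3 bond of 6 is cut back to 2, where the masked aldehyde and the acetal ether jointly direct lithiation to the carbon between them.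

**20 back to 11.** The pyranone of 20 is cut at O1'–C2' and C2'–C3' back to the ortho-hydroxyacetophenone 18; with one phenol left, the ring oxygen must end up next to iodine. The iodine of 18 is placed ortho to the chelated phenol of 17. The ester carbon of 17 comes from triflate 16 by carbonylation. Triflate 16 comes from the symmetric diol 15, in which both hydroxyls are equivalent. Diol 15 comes from 14, whose acetyl group is introduced between the two methoxy groups of 11 by directed lithiation.

## Alternatives that were turned down

**Alternative 1:** Ring C is cut at C7'–C8' and C4a'–C5', giving a three-carbon bis-nucleophile and a three-carbon bis-electrophile. In the forward direction TiCl4 would condense bis(silyloxy)diene A2, whose terminal carbon already carries the 1,4,5-trimethoxy-7-methylnaphthalen-2-yl group, with silyl enol ether A3 to give the pentasubstituted 2-acetyl-3-hydroxybenzoate A1. Pyranone closure, oxidative demethylation, cleavage of the peri methyl ether and ester hydrolysis would follow.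
- For it: the crowded biaryl bond is never made by cross-coupling, and A1 arrives with acetyl, hydroxyl, ester, methyl and aryl in the right order. It needs neither a halogenation of ring C nor a hindered coupling, and on these two points it is stronger than the chosen route.
- Against it: the juglone half must first be made as a 2-substituted trimethoxynaphthalene, so the central regiochemical question (C2 versus C3) is only moved into the preparation of A2. A diene carrying a bulky, electron-rich naphthyl group at its reacting terminus is a poor partner, and its orientation towards the unsymmetrical A3 rests on a kinetic preference. The electron-rich naphthalene must survive TiCl4, and the end needs a selective ether cleavage beside a quinone.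
- Comparison: the chosen strategy is of similar length but ties the position of the juglone hydroxyl to the biaryl bond through one benzaldehyde and delivers the C5 hydroxyl free.

**Alternative 2:** Ring B is cut at C4–C3, C2–C1 and C1–C8a. On heating, the chromium alkoxycarbene complex A5 and the terminal alkyne A6 would combine with one carbonyl ligand to give the 4-methoxy-1-naphthol A4; oxidation to the quinone, cleavage of the C5 methyl ether and ester hydrolysis would finish.
- For it: it is highly convergent. The terminal alkyne reliably places the chromone next to the phenolic carbon, and the ortho-methoxy group of the carbene aryl ends up peri to C4. In regiocontrol of ring B and in step count after fragment union it is as strong as or stronger than the chosen route.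
- Against it: stoichiometric chromium from Cr(CO)6 is needed. The alkyne is flanked by a methyl group and O1' and is electron-poor, which favours the known side paths of this benzannulation (cyclobutenone and indene formation). The pyranone C2'=C3' enone is a possible acceptor for the carbene. A6 must still be made from the same 8-iodochromone 20, so the chromone half is no shorter. The end again needs ether cleavage next to a quinone.
- Comparison: the chosen strategy offers a metal-free ring formation at room temperature and a C5 hydroxyl that needs no deprotection.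

**Alternative 3:** Ring A is cut at C8–C8a and C5–C4a on the quinone oxidation level. The silyl vinylketene acetal A9 would add to the bromoquinone A8 across the bromine-bearing double bond, and loss of hydrogen bromide, methanol and silicon would give the juglone ester A7 directly.
- For it: it is the shortest route. The bromine directs the nucleophilic diene terminus to the unsubstituted carbon, which gives the required 5-hydroxy-7-methyl pattern, and the reaction is thermal and mild. In step economy and in how directly the ring-forming step reaches the final oxidation state it is stronger than the chosen strategy.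
- Against it: the regiochemistry rests on a kinetic orientation rule on a quinone that also carries a second, remote substituent. The strongly nucleophilic ketene acetal can instead reduce the electron-poor aryl quinone or add to it in a conjugate fashion. A8 is a reactive intermediate. The methyl ester of A7 must be cleaved with the quinone present.
- Comparison: the chosen strategy builds ring A on a robust dimethyl ether, keeps every quinone to the last two steps, hydrolyses the ester beforehand and fixes the regiochemistry by constitution.

Key step: step 14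

## Route

Step 1
Reactants: 1 5-hydroxy-2-methoxybenzaldehyde
Product: 2 2-methoxy-5-(methoxymethoxy)benzaldehyde
Conditions: MOMCl, i-Pr2NEt, CH2Cl2, 0 °C to rt
Reagents that add atoms: chloromethyl methyl ether, COCCl
Why: O-alkylation of the phenol gives the acetal ether, a strong ortho-director for step 2 that is later removed without touching the methyl ether.

Step 2
Reactants: 2 2-methoxy-5-(methoxymethoxy)benzaldehyde
Product: 6 6-methoxy-3-(methoxymethoxy)-2-methylbenzaldehyde, via lithium amino alkoxide 3 (not isolated), via aryllithium 4 (not isolated), via methylated amino alkoxide 5 (not isolated)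
Conditions: LiN(Me)CH2CH2NMe2 (from Me(H)NCH2CH2NMe2 and n-BuLi), THF, −20 °C; n-BuLi (3 equiv), −20 °C; MeI, −78 °C to rt; aq. NH4Cl
Reagents that add atoms: iodomethane, CI
Why: Directed ortho-metalation: the amide adds to the aldehyde and masks it as alkoxide 3, and this group and the acetal ether together direct n-BuLi to the one carbon between them. Methylation of 4 and aqueous work-up return the aldehyde.

Step 3
Reactants: 6 6-methoxy-3-(methoxymethoxy)-2-methylbenzaldehyde
Product: 7 3-hydroxy-6-methoxy-2-methylbenzaldehyde
Conditions: HCl (2 M in MeOH), 50 °C; then H2O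
Reagents that add atoms: none
Why: Acid-catalysed acetal exchange removes the methoxymethyl group as dimethoxymethane and leaves the aryl methyl ether; the free phenol is needed as director in step 4.

Step 4
Reactants: 7 3-hydroxy-6-methoxy-2-methylbenzaldehyde
Product: 8 4-bromo-3-hydroxy-6-methoxy-2-methylbenzaldehyde
Conditions: NBS, i-Pr2NH (10 mol %), CH2Cl2, 0 °C
Reagents that add atoms: N-bromosuccinimide, O=C1CCC(=O)N1Br
Why: Electrophilic aromatic bromination under amine catalysis goes ortho to the free phenol; its para position carries the methoxy group and its other ortho position the methyl group, so only C4 is open to it.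

Step 5
Reactants: 8 4-bromo-3-hydroxy-6-methoxy-2-methylbenzaldehyde
Product: 9 4-bromo-3,6-dimethoxy-2-methylbenzaldehyde
Conditions: MeI, K2CO3, DMF, rt
Reagents that add atoms: iodomethane, CI
Why: Williamson O-methylation of the phenoxide; the aldehyde and aryl bromide are inert to carbonate.

Step 6
Reactants: 9 4-bromo-3,6-dimethoxy-2-methylbenzaldehyde
Product: 10 3,6-dimethoxy-2-methyl-4-(4,4,5,5-tetramethyl-1,3,2-dioxaborolan-2-yl)benzaldehyde
Conditions: B2pin2, PdCl2(dppf) (3 mol %), KOAc, 1,4-dioxane, 90 °C
Reagents that add atoms: bis(pinacolato)diboron, CC1(C)OB(OC1(C)C)B1OC(C)(C)C(C)(C)O1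
Why: Miyaura borylation; the bromide para to the formyl group adds readily to palladium and KOAc is mild enough for the aldehyde.

Step 7
Reactants: 11 1,3-dimethoxy-5-methylbenzene
Product: 14 1-(2,6-dimethoxy-4-methylphenyl)ethan-1-one, via aryllithium 12 (not isolated), via tetrahedral adduct 13 (not isolated)
Conditions: n-BuLi, THF, 0 °C to rt; MeC(O)N(OMe)Me, −78 °C to rt; aq. NH4Cl
Reagents that add atoms: N-methoxy-N-methylacetamide, CC(=O)N(C)OC
Why: Directed ortho-lithiation occurs at the carbon between the two methoxy groups; acylation with the N-methoxy-N-methyl amide stops at the chelated adduct 13, which releases the ketone on work-up.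

Step 8
Reactants: 14 1-(2,6-dimethoxy-4-methylphenyl)ethan-1-one
Product: 15 1-(2,6-dihydroxy-4-methylphenyl)ethan-1-one
Conditions: BBr3 (3 equiv), CH2Cl2, −78 °C to rt; H2O
Reagents that add atoms: none
Why: Lewis-acid cleavage of both aryl methyl ethers, assisted by chelation to the ortho carbonyl.

Step 9
Reactants: 15 1-(2,6-dihydroxy-4-methylphenyl)ethan-1-one
Product: 16 2-acetyl-3-hydroxy-5-methylphenyl trifluoromethanesulfonate
Conditions: Tf2O (1.0 equiv), pyridine, CH2Cl2, −78 to 0 °C
Reagents that add atoms: trifluoromethanesulfonic anhydride, O=S(=O)(OS(=O)(=O)C(F)(F)F)C(F)(F)F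
Why: O-sulfonylation of a symmetric diol, so either hydroxyl gives the same product; the second hydroxyl stays hydrogen-bonded to the ketone and is deactivated by the new sulfonate, which stops the reaction at the monotriflate.

Step 10
Reactants: 16 2-acetyl-3-hydroxy-5-methylphenyl trifluoromethanesulfonate
Product: 17 methyl 2-acetyl-3-hydroxy-5-methylbenzoate
Conditions: Pd(OAc)2 (5 mol %), dppp, CO (1 atm), Et3N, MeOH/DMSO, 70 °C
Reagents that add atoms: carbon monoxide, [C-]#[O+]; methanol, CO
Why: Palladium-catalysed methoxycarbonylation of the aryl triflate (oxidative addition, CO insertion, methanolysis); the free phenol and the ketone are tolerated.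

Step 11
Reactants: 17 methyl 2-acetyl-3-hydroxy-5-methylbenzoate
Product: 18 methyl 2-acetyl-3-hydroxy-4-iodo-5-methylbenzoate
Conditions: NIS, CF3CO2H (cat.), MeCN, 0 °C to rt
Reagents that add atoms: N-iodosuccinimide, O=C1CCC(=O)N1I
Why: Electrophilic aromatic iodination; chelated ortho-hydroxy aryl ketones react ortho to the hydroxyl, and the para carbon lies between the methyl and the ester group and is the more hindered one.

Step 12
Reactants: 18 methyl 2-acetyl-3-hydroxy-4-iodo-5-methylbenzoate
Product: 20 methyl 8-iodo-7-methyl-4-oxo-4H-chromene-5-carboxylate, via enaminone 19 (not isolated)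
Conditions: Me2NCH(OMe)2, toluene, 95 °C; then conc. HCl, CH2Cl2, rt
Reagents that add atoms: N,N-dimethylformamide dimethyl acetal, COC(OC)N(C)C
Why: Condensation at the acetyl methyl group gives enaminone 19, and acid-promoted conjugate addition of the phenol with loss of dimethylamine closes the pyranone (enaminone chromone synthesis). Only one phenol is present, so O1' is necessarily the oxygen next to iodine.

Step 13
Reactants: 20 methyl 8-iodo-7-methyl-4-oxo-4H-chromene-5-carboxylate; 10 3,6-dimethoxy-2-methyl-4-(4,4,5,5-tetramethyl-1,3,2-dioxaborolan-2-yl)benzaldehyde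
Product: 21 methyl 8-(4-formyl-2,5-dimethoxy-3-methylphenyl)-7-methyl-4-oxo-4H-chromene-5-carboxylate
Conditions: Pd(OAc)2 (5 mol %), SPhos, K3PO4, toluene/H2O (10:1), 80 °C
Reagents that add atoms: none
Why: Suzuki–Miyaura coupling; the bulky dialkylbiarylphosphine allows a biaryl with three ortho substituents to form, and the mild phosphate base spares the pyranone, the aldehyde and the ester.

Step 14
Reactants: 21 methyl 8-(4-formyl-2,5-dimethoxy-3-methylphenyl)-7-methyl-4-oxo-4H-chromene-5-carboxylate; 22 tert-butyl (E)-but-2-enoate
Product: 24 tert-butyl rac-(1R,2R,3S)-1-hydroxy-5,8-dimethoxy-6-[5-(methoxycarbonyl)-7-methyl-4-oxo-4H-chromen-8-yl]-3-methyl-1,2,3,4-tetrahydronaphthalene-2-carboxylate (target locants: C5 hydroxyl cis to the C6 ester, C7 methyl trans to the C6 ester), via dienol 23 (not isolated)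
Conditions: hν (365 nm), Ti(OiPr)4 (2 equiv), 22 (10 equiv), degassed toluene, rt; aq. NaHCO3
Reagents that add atoms: none
Why: Excitation of the formyl group of 21 near 365 nm, intersystem crossing and 1,5-hydrogen transfer from the ortho methyl group give a biradical that relaxes to dienol 23 with the hydroxyl turned away from the methylene, a dearomatised diene that Ti(OiPr)4 holds as a titanium dienolate. The closest known reaction type is the photoenolisation/Diels–Alder reaction of 3,6-dimethoxy-2-methylbenzaldehydes with acrylates and enones, including its Ti(OiPr)4-assisted form. Ring A closes by an intermolecular suprafacial [4+2] cycloaddition that forms C7–C8 and C5–C6 and restores the aromaticity of ring B, which is the driving force. C5 and C6 are set cis by the endo approach of the ester carbonyl under the outward hydroxyl, reinforced when titanium bridges the dienol oxygen and the ester carbonyl; C7 is set trans to C6 because the E geometry of 22 is carried over; the product is racemic. The step needs head-to-head regioselectivity, which the hydroxyl donor secures by placing the largest HOMO coefficient on the methylene terminus C8, so that C8 bonds to the β-carbon of 22. It also needs hydrogen abstraction only from the ring B methyl group, which is the only C–H within reach of the excited formyl oxygen. An excess of 22 and a wavelength at which the chromone absorbs weakly are chosen so that trapping outruns reversion of 23 to 21 and chromone photochemistry. All three stereocentres are removed later, so the diastereomer ratio does not matter.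

Step 15
Reactants: 24 tert-butyl rac-(1R,2R,3S)-1-hydroxy-5,8-dimethoxy-6-[5-(methoxycarbonyl)-7-methyl-4-oxo-4H-chromen-8-yl]-3-methyl-1,2,3,4-tetrahydronaphthalene-2-carboxylate
Product: 25 tert-butyl rac-(2R,3S)-5,8-dimethoxy-6-[5-(methoxycarbonyl)-7-methyl-4-oxo-4H-chromen-8-yl]-3-methyl-1-oxo-1,2,3,4-tetrahydronaphthalene-2-carboxylate
Conditions: Dess–Martin periodinane, NaHCO3, CH2Cl2, 0 °C to rt
Reagents that add atoms: none
Why: Dess–Martin oxidation of the benzylic secondary alcohol under buffered, non-basic conditions avoids dehydration or retro-aldol cleavage of the β-hydroxy ester; the α-centre of the resulting β-keto ester is labile and is lost in the next step.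

Step 16
Reactants: 25 tert-butyl rac-(2R,3S)-5,8-dimethoxy-6-[5-(methoxycarbonyl)-7-methyl-4-oxo-4H-chromen-8-yl]-3-methyl-1-oxo-1,2,3,4-tetrahydronaphthalene-2-carboxylate
Product: 27 methyl 8-(1,4-dimethoxy-7-methyl-5-oxo-5,6,7,8-tetrahydronaphthalen-2-yl)-7-methyl-4-oxo-4H-chromene-5-carboxylate (racemic), via keto acid 26 (not isolated)
Conditions: TsOH·H2O (0.2 equiv), toluene, 90 °C
Reagents that add atoms: none
Why: Acid-catalysed loss of 2-methylpropene from the tert-butyl ester gives β-keto acid 26, which decarboxylates through the cyclic six-membered transition state; the methyl ester is not affected.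

Step 17
Reactants: 27 methyl 8-(1,4-dimethoxy-7-methyl-5-oxo-5,6,7,8-tetrahydronaphthalen-2-yl)-7-methyl-4-oxo-4H-chromene-5-carboxylate
Product: 28 8-(1,4-dimethoxy-7-methyl-5-oxo-5,6,7,8-tetrahydronaphthalen-2-yl)-7-methyl-4-oxo-4H-chromene-5-carboxylic acid (racemic)
Conditions: 3 M aq. H2SO4/AcOH (1:2), 100 °C
Reagents that add atoms: water, O
Why: Acid-catalysed ester hydrolysis; chromone, aryl methyl ethers and the tetralone are stable to hot aqueous acid, and the step is placed here because hydroxide would open the pyranone and the later quinone should not be heated in acid.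

Step 18
Reactants: 28 8-(1,4-dimethoxy-7-methyl-5-oxo-5,6,7,8-tetrahydronaphthalen-2-yl)-7-methyl-4-oxo-4H-chromene-5-carboxylic acid
Product: 29 7-methyl-8-(7-methyl-1,4,5-trioxo-1,4,5,6,7,8-hexahydronaphthalen-2-yl)-4-oxo-4H-chromene-5-carboxylic acid (racemic)
Conditions: (NH4)2Ce(NO3)6 (2.5 equiv), MeCN/H2O (2:1), 0 °C
Reagents that add atoms: water, O
Why: Oxidative demethylation of the para-dimethoxyarene: one-electron oxidation, addition of water at the methoxy-bearing carbons and loss of methanol give the quinone; chromone, acid and ketone are inert.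

Step 19
Reactants: 29 7-methyl-8-(7-methyl-1,4,5-trioxo-1,4,5,6,7,8-hexahydronaphthalen-2-yl)-4-oxo-4H-chromene-5-carboxylic acid
Product: 31 8-(5-hydroxy-7-methyl-1,4-dioxo-1,4-dihydronaphthalen-2-yl)-7-methyl-4-oxo-4H-chromene-5-carboxylic acid (target), via naphthalenetriol 30 (not isolated)
Conditions: TsOH·H2O (cat.), AcOH, 50 °C, Ar; then (NH4)2Ce(NO3)6 (2.1 equiv), MeCN/H2O, 0 °C
Reagents that add atoms: none
Why: Acid-catalysed enolisation moves the hydrogens of C6, C7 and C8 onto the three oxygens, an internal redox isomerisation of the kind used to aromatise quinone Diels–Alder adducts, and gives the aromatic triol 30. Two-electron oxidation of its para-dihydroxy ring then gives the quinone and leaves the C5 hydroxyl, hydrogen-bonded to C4=O, free.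

## Compound list

1 | 5-hydroxy-2-methoxybenzaldehyde | COc1ccc(O)cc1C=O | starting material
2 | 2-methoxy-5-(methoxymethoxy)benzaldehyde | COCOc1ccc(OC)c(C=O)c1 | intermediate
3 | lithium [2-methoxy-5-(methoxymethoxy)phenyl]{[2-(dimethylamino)ethyl](methyl)amino}methanolate (not isolated) | COCOc1ccc(OC)c(C([O-])N(C)CCN(C)C)c1.[Li+] | intermediate
4 | 6-lithio derivative of 3, lithium on the ring carbon between the carbinol carbon and the acetal ether (not isolated) | [Li]c1c(OCOC)ccc(OC)c1C([O-])N(C)CCN(C)C.[Li+] | intermediate
5 | lithium [6-methoxy-3-(methoxymethoxy)-2-methylphenyl]{[2-(dimethylamino)ethyl](methyl)amino}methanolate (not isolated) | COCOc1ccc(OC)c(C([O-])N(C)CCN(C)C)c1C.[Li+] | intermediate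
6 | 6-methoxy-3-(methoxymethoxy)-2-methylbenzaldehyde | COCOc1ccc(OC)c(C=O)c1C | intermediate
7 | 3-hydroxy-6-methoxy-2-methylbenzaldehyde | COc1ccc(O)c(C)c1C=O | intermediate
8 | 4-bromo-3-hydroxy-6-methoxy-2-methylbenzaldehyde | COc1cc(Br)c(O)c(C)c1C=O | intermediate
9 | 4-bromo-3,6-dimethoxy-2-methylbenzaldehyde | COc1cc(Br)c(OC)c(C)c1C=O | intermediate
10 | 3,6-dimethoxy-2-methyl-4-(4,4,5,5-tetramethyl-1,3,2-dioxaborolan-2-yl)benzaldehyde | COc1cc(B2OC(C)(C)C(C)(C)O2)c(OC)c(C)c1C=O | intermediate
11 | 1,3-dimethoxy-5-methylbenzene | COc1cc(C)cc(OC)c1 | starting material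
12 | (2,6-dimethoxy-4-methylphenyl)lithium (not isolated) | [Li]c1c(OC)cc(C)cc1OC | intermediate
13 | lithium 1-(2,6-dimethoxy-4-methylphenyl)-1-[methoxy(methyl)amino]ethan-1-olate (not isolated) | COc1cc(C)cc(OC)c1C(C)([O-])N(C)OC.[Li+] | intermediate
14 | 1-(2,6-dimethoxy-4-methylphenyl)ethan-1-one | COc1cc(C)cc(OC)c1C(C)=O | intermediate
15 | 1-(2,6-dihydroxy-4-methylphenyl)ethan-1-one | CC(=O)c1c(O)cc(C)cc1O | intermediate
16 | 2-acetyl-3-hydroxy-5-methylphenyl trifluoromethanesulfonate | CC(=O)c1c(O)cc(C)cc1OS(=O)(=O)C(F)(F)F | intermediate
17 | methyl 2-acetyl-3-hydroxy-5-methylbenzoate | COC(=O)c1cc(C)cc(O)c1C(C)=O | intermediate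
18 | methyl 2-acetyl-3-hydroxy-4-iodo-5-methylbenzoate | COC(=O)c1cc(C)c(I)c(O)c1C(C)=O | intermediate
19 | methyl 2-[(2E)-3-(dimethylamino)prop-2-enoyl]-3-hydroxy-4-iodo-5-methylbenzoate (not isolated) | COC(=O)c1cc(C)c(I)c(O)c1C(=O)/C=C/N(C)C | intermediate
20 | methyl 8-iodo-7-methyl-4-oxo-4H-chromene-5-carboxylate | COC(=O)c1cc(C)c(I)c2occc(=O)c12 | intermediate
21 | methyl 8-(4-formyl-2,5-dimethoxy-3-methylphenyl)-7-methyl-4-oxo-4H-chromene-5-carboxylate | COc1cc(-c2c(C)cc(C(=O)OC)c3c(=O)ccoc23)c(OC)c(C)c1C=O | intermediate
22 | tert-butyl (E)-but-2-enoate | C/C=C/C(=O)OC(C)(C)C | starting material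
23 | methyl 8-[4-(hydroxymethylidene)-2,5-dimethoxy-3-methylidenecyclohexa-1,5-dien-1-yl]-7-methyl-4-oxo-4H-chromene-5-carboxylate, hydroxyl turned away from the methylidene group (not isolated) | O/C=C1/C(=C)C(OC)=C(c2c(C)cc(C(=O)OC)c3c(=O)ccoc23)C=C1OC | intermediate
24 | tert-butyl rac-(1R,2R,3S)-1-hydroxy-5,8-dimethoxy-6-[5-(methoxycarbonyl)-7-methyl-4-oxo-4H-chromen-8-yl]-3-methyl-1,2,3,4-tetrahydronaphthalene-2-carboxylate (one enantiomer drawn) | COc1cc(-c2c(C)cc(C(=O)OC)c3c(=O)ccoc23)c(OC)c2c1[C@H](O)[C@H](C(=O)OC(C)(C)C)[C@@H](C)C2 | intermediate
25 | tert-butyl rac-(2R,3S)-5,8-dimethoxy-6-[5-(methoxycarbonyl)-7-methyl-4-oxo-4H-chromen-8-yl]-3-methyl-1-oxo-1,2,3,4-tetrahydronaphthalene-2-carboxylate (one enantiomer drawn) | COc1cc(-c2c(C)cc(C(=O)OC)c3c(=O)ccoc23)c(OC)c2c1C(=O)[C@H](C(=O)OC(C)(C)C)[C@@H](C)C2 | intermediate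
26 | rac-(2R,3S)-5,8-dimethoxy-6-[5-(methoxycarbonyl)-7-methyl-4-oxo-4H-chromen-8-yl]-3-methyl-1-oxo-1,2,3,4-tetrahydronaphthalene-2-carboxylic acid (not isolated) | COc1cc(-c2c(C)cc(C(=O)OC)c3c(=O)ccoc23)c(OC)c2c1C(=O)[C@H](C(=O)O)[C@@H](C)C2 | intermediate
27 | methyl 8-(1,4-dimethoxy-7-methyl-5-oxo-5,6,7,8-tetrahydronaphthalen-2-yl)-7-methyl-4-oxo-4H-chromene-5-carboxylate (racemic) | COc1cc(-c2c(C)cc(C(=O)OC)c3c(=O)ccoc23)c(OC)c2c1C(=O)CC(C)C2 | intermediate
28 | 8-(1,4-dimethoxy-7-methyl-5-oxo-5,6,7,8-tetrahydronaphthalen-2-yl)-7-methyl-4-oxo-4H-chromene-5-carboxylic acid (racemic) | COc1cc(-c2c(C)cc(C(=O)O)c3c(=O)ccoc23)c(OC)c2c1C(=O)CC(C)C2 | intermediate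
29 | 7-methyl-8-(7-methyl-1,4,5-trioxo-1,4,5,6,7,8-hexahydronaphthalen-2-yl)-4-oxo-4H-chromene-5-carboxylic acid (racemic) | CC1CC(=O)C2=C(C1)C(=O)C(c1c(C)cc(C(=O)O)c3c(=O)ccoc13)=CC2=O | intermediate
30 | 7-methyl-4-oxo-8-(1,4,5-trihydroxy-7-methylnaphthalen-2-yl)-4H-chromene-5-carboxylic acid (not isolated) | Cc1cc(O)c2c(O)cc(-c3c(C)cc(C(=O)O)c4c(=O)ccoc34)c(O)c2c1 | intermediate
31 | 8-(5-hydroxy-7-methyl-1,4-dioxo-1,4-dihydronaphthalen-2-yl)-7-methyl-4-oxo-4H-chromene-5-carboxylic acid | Cc1cc(O)c2c(c1)C(=O)C(c1c(C)cc(C(=O)O)c3c(=O)ccoc13)=CC2=O | target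

## Step count and least certain steps

Total step count: 19. Longest linear sequence: 13 steps (steps 7–12, then 13–19 from 11; the branch from 1, steps 1–6 then 13–19, has the same length).

**Step 14 (key step).** The most likely failure is slow trapping of dienol 23 by the β-substituted, singly activated alkene 22. The dienol then reverts thermally to 21, conversion stalls, and light absorbed by the chromone slowly degrades the material. Fallback: from 21, irradiate under the same conditions with the doubly activated di-tert-butyl 2-ethylidenepropanedioate F1. This should give the geminal diester tetralol F2 with the same orientation (C8 bonds to the ethylidene carbon). Dess–Martin oxidation gives the keto diester F3, and TsOH in toluene at 100 °C removes both tert-butyl groups and both carboxyl groups. The route is rejoined at 27.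

**Step 19.** The acylquinone 29 is a strong electrophile. Instead of enolising cleanly it may add a second molecule or solvent, or the isomerisation may stop at a partly tautomerised stage, so that oxidation gives mixtures. Fallback: from 28, ring A is aromatised before any quinone exists. α-Bromination with CuBr2 (EtOAc/CHCl3, reflux) gives the bromo ketone F4; dehydrobromination and tautomerisation with LiBr/Li2CO3 in DMF at 110 °C give the naphthol F5; oxidative demethylation of its dimethoxy ring with (NH4)2Ce(NO3)6 gives 31 directly.

**Step 11.** Ortho selectivity may be incomplete, with attack para to the hydroxyl between methyl and ester, or the ketone may be iodinated at its α-carbon under the acidic conditions. Fallback: from 15, the symmetric diol is iodinated first (NIS, 1 equiv), where only one ring position exists, to give the iodo diol F6. Triflation at the less hindered hydroxyl, remote from iodine (Tf2O, pyridine), gives the iodo triflate F7. Pyranone closure as in step 12 gives the chromenyl triflate F8. Suzuki coupling with 10, in which the iodide reacts before the triflate (Pd(PPh3)4, K3PO4, dioxane), gives the biaryl triflate F9, and methoxycarbonylation as in step 10 rejoins the route at 21. The selectivity question is thereby moved from C–I bond formation to a sterically governed O-sulfonylation.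

**Step 13.** Transmetalation at the doubly ortho-substituted C8' may be slow, so that protodeboronation of the electron-rich boronate and base-induced opening of the pyranone compete. Fallback: a hydroxide-free Stille coupling. From 9, Pd(PPh3)4 and (Me3Sn)2 in toluene at 100 °C give the arylstannane F10, which is coupled with 20 (Pd2(dba)3, P(t-Bu)3, CsF, dioxane, 90 °C) to rejoin the route at 21.

## Further compounds

F1 | step 14 | di-tert-butyl 2-ethylidenepropanedioate | CC=C(C(=O)OC(C)(C)C)C(=O)OC(C)(C)C
F2 | step 14 | di-tert-butyl 1-hydroxy-5,8-dimethoxy-6-[5-(methoxycarbonyl)-7-methyl-4-oxo-4H-chromen-8-yl]-3-methyl-3,4-dihydronaphthalene-2,2(1H)-dicarboxylate (racemic diastereomer mixture) | COc1cc(-c2c(C)cc(C(=O)OC)c3c(=O)ccoc23)c(OC)c2c1C(O)C(C(=O)OC(C)(C)C)(C(=O)OC(C)(C)C)C(C)C2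
F3 | step 14 | di-tert-butyl 5,8-dimethoxy-6-[5-(methoxycarbonyl)-7-methyl-4-oxo-4H-chromen-8-yl]-3-methyl-1-oxo-3,4-dihydronaphthalene-2,2(1H)-dicarboxylate (racemic) | COc1cc(-c2c(C)cc(C(=O)OC)c3c(=O)ccoc23)c(OC)c2c1C(=O)C(C(=O)OC(C)(C)C)(C(=O)OC(C)(C)C)C(C)C2
F4 | step 19 | 8-(6-bromo-1,4-dimethoxy-7-methyl-5-oxo-5,6,7,8-tetrahydronaphthalen-2-yl)-7-methyl-4-oxo-4H-chromene-5-carboxylic acid (racemic diastereomer mixture) | COc1cc(-c2c(C)cc(C(=O)O)c3c(=O)ccoc23)c(OC)c2c1C(=O)C(Br)C(C)C2
F5 | step 19 | 8-(5-hydroxy-1,4-dimethoxy-7-methylnaphthalen-2-yl)-7-methyl-4-oxo-4H-chromene-5-carboxylic acid | COc1cc(-c2c(C)cc(C(=O)O)c3c(=O)ccoc23)c(OC)c2cc(C)cc(O)c12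
F6 | step 11 | 1-(2,6-dihydroxy-3-iodo-4-methylphenyl)ethan-1-one | CC(=O)c1c(O)cc(C)c(I)c1O
F7 | step 11 | 2-acetyl-3-hydroxy-4-iodo-5-methylphenyl trifluoromethanesulfonate | CC(=O)c1c(O)c(I)c(C)cc1OS(=O)(=O)C(F)(F)F
F8 | step 11 | 8-iodo-7-methyl-4-oxo-4H-chromen-5-yl trifluoromethanesulfonate | Cc1cc(OS(=O)(=O)C(F)(F)F)c2c(=O)ccoc2c1I
F9 | step 11 | 8-(4-formyl-2,5-dimethoxy-3-methylphenyl)-7-methyl-4-oxo-4H-chromen-5-yl trifluoromethanesulfonate | COc1cc(-c2c(C)cc(OS(=O)(=O)C(F)(F)F)c3c(=O)ccoc23)c(OC)c(C)c1C=O
F10 | step 13 | 3,6-dimethoxy-2-methyl-4-(trimethylstannyl)benzaldehyde | COc1cc([Sn](C)(C)C)c(OC)c(C)c1C=O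
A1 | alternative 1 | methyl 2-acetyl-3-hydroxy-5-methyl-4-(1,4,5-trimethoxy-7-methylnaphthalen-2-yl)benzoate | CC(=O)c1c(O)c(-c2cc(OC)c3c(OC)cc(C)cc3c2OC)c(C)cc1C(=O)OC
A2 | alternative 1 | 2-[2,4-bis(trimethylsilyloxy)penta-1,3-dien-1-yl]-1,4,5-trimethoxy-7-methylnaphthalene | CC(O[Si](C)(C)C)=CC(O[Si](C)(C)C)=Cc1cc(OC)c2c(OC)cc(C)cc2c1OC
A3 | alternative 1 | methyl 2-oxo-4-(trimethylsilyloxy)pent-3-enoate | COC(=O)C(=O)C=C(C)O[Si](C)(C)C
A4 | alternative 2 | methyl 8-(1-hydroxy-4,5-dimethoxy-7-methylnaphthalen-2-yl)-7-methyl-4-oxo-4H-chromene-5-carboxylate | COc1cc(-c2c(C)cc(C(=O)OC)c3c(=O)ccoc23)c(O)c2cc(C)cc(OC)c12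
A5 | alternative 2 | pentacarbonyl[methoxy(2-methoxy-4-methylphenyl)methylidene]chromium | COC(c1ccc(C)cc1OC)=[Cr](=C=O)(=C=O)(=C=O)(=C=O)=C=O
A6 | alternative 2 | methyl 8-ethynyl-7-methyl-4-oxo-4H-chromene-5-carboxylate | C#Cc1c(C)cc(C(=O)OC)c2c(=O)ccoc12
A7 | alternative 3 | methyl 8-(5-hydroxy-7-methyl-1,4-dioxo-1,4-dihydronaphthalen-2-yl)-7-methyl-4-oxo-4H-chromene-5-carboxylate | Cc1cc(O)c2c(c1)C(=O)C(c1c(C)cc(C(=O)OC)c3c(=O)ccoc13)=CC2=O
A8 | alternative 3 | methyl 8-(4-bromo-3,6-dioxocyclohexa-1,4-dien-1-yl)-7-methyl-4-oxo-4H-chromene-5-carboxylate | COC(=O)c1cc(C)c(C2=CC(=O)C(Br)=CC2=O)c2occc(=O)c12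
A9 | alternative 3 | [(1-methoxy-3-methylbuta-1,3-dien-1-yl)oxy]trimethylsilane | C=C(C)C=C(OC)O[Si](C)(C)C
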